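**Plan**

- Retrosynthesis: the three benzyl groups (two ethers, one ester) come off last. Ring B is then cut across B C1–B C2 and B C5–B C6.
- Enabling feature (each ring numbered from its carbonyl-bearing carbon C1, hydroxyl on C2, methyl on C6): ring B atoms C2–C5 are an acetoacetate unit whose C4 oxygen already carries the ring A acyl group, and atoms C6–C1 are a but-2-ynoate already esterified to ring C. Ring B is therefore the aromatised [4+2] adduct of a ketene acetal diene and an alkynoate.
- Further cuts: the enol ester C–O bond of the diene (ring A acid chloride + methyl acetoacetate) and the aryl ester of the ynoate (ring C phenol + but-2-ynoic acid).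
- Forward: ring C arm from orsellinic acid (steps 1–5), ring A arm from methyl orsellinate (steps 6–12), ring B closed last by cycloaddition and aromatisation (step 13), hydrogenolysis (step 14).
- Stereochemistry: the target has no stereocentre and no stereogenic double bond. The alkene geometries of 17 and 18 and the single sp3 centre of adduct 19 disappear when ring B aromatises.

Key step: step 13

Remark: 17 and 18 are drawn as the geometric isomers expected to predominate; the other isomers would lead to the same aromatic ring B, so isomer mixtures would be carried forward unseparated.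

**Ring C arm**

Step 1
Reactants: 1 orsellinic acid (2,4-dihydroxy-6-methylbenzoic acid)
Product: 2 benzyl 2,4-dihydroxy-6-methylbenzoate
Conditions: BnBr, KHCO3, DMF, rt
Reagents that add atoms: benzyl bromide, BrCc1ccccc1
Why: Hydrogencarbonate deprotonates only the carboxylic acid, so SN2 O-alkylation of the carboxylate should give the benzyl ester and leave both phenols free.

Step 2
Reactants: 2 benzyl 2,4-dihydroxy-6-methylbenzoate
Product: 3 benzyl 4-(allyloxy)-2-hydroxy-6-methylbenzoate
Conditions: allyl bromide (1.05 equiv), K2CO3, acetone, reflux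
Reagents that add atoms: allyl bromide, C=CCBr
Why: Williamson ether synthesis in which the 2-hydroxyl is held in a hydrogen bond to the ester carbonyl, so the more acidic, unhindered 4-hydroxyl should be alkylated selectively by one equivalent of halide.

Step 3
Reactants: 3 benzyl 4-(allyloxy)-2-hydroxy-6-methylbenzoate
Product: 4 benzyl 4-(allyloxy)-2-(benzyloxy)-6-methylbenzoate
Conditions: BnBr, K2CO3, DMF, 60 °C
Reagents that add atoms: benzyl bromide, BrCc1ccccc1
Why: Williamson ether synthesis under more forcing conditions should benzylate the remaining chelated phenol, while the allyl ether and the hindered benzyl ester are inert to carbonate.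

Step 4
Reactants: 4 benzyl 4-(allyloxy)-2-(benzyloxy)-6-methylbenzoate
Product: 5 benzyl 2-(benzyloxy)-4-hydroxy-6-methylbenzoate (ring C phenol)
Conditions: Pd(PPh3)4 (cat.), morpholine, THF, rt
Reagents that add atoms: none
Why: Tsuji–Trost deallylation in which zerovalent palladium ionises the aryl allyl ether to a π-allyl complex and the phenoxide, morpholine captures the allyl group, and benzyl ether and benzyl ester stay untouched because no hydrogen is present.

Step 5
Reactants: 5 benzyl 2-(benzyloxy)-4-hydroxy-6-methylbenzoate; 6 but-2-ynoic acid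
Product: 7 benzyl 2-(benzyloxy)-4-(but-2-ynoyloxy)-6-methylbenzoate (ring C but-2-ynoate)
Conditions: DCC, DMAP (cat.), CH2Cl2, 0 °C to rt
Reagents that add atoms: none
Why: Steglich esterification, in which DCC activates the alkynoic acid as its O-acylisourea and a small amount of DMAP relays the acyl group to the only free phenol, is the usual way to aryl but-2-ynoates.

**Ring A arm**

Step 6
Reactants: 8 methyl orsellinate (methyl 2,4-dihydroxy-6-methylbenzoate)
Product: 9 methyl 2-hydroxy-4-methoxy-6-methylbenzoate
Conditions: MeI (1.1 equiv), K2CO3, acetone, reflux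
Reagents that add atoms: iodomethane, CI
Why: Williamson ether synthesis that should be selective for the 4-hydroxyl because the 2-hydroxyl is hydrogen-bonded to the ester carbonyl and much less nucleophilic.

Step 7
Reactants: 9 methyl 2-hydroxy-4-methoxy-6-methylbenzoate
Product: 11 methyl 2,5-dihydroxy-4-methoxy-6-methylbenzoate, via aryl potassium sulfate 10 (not isolated)
Conditions: K2S2O8, aq KOH, 5 to 20 °C; then aq HCl, 80 °C
Reagents that add atoms: potassium peroxodisulfate, [K+].[K+].[O-]S(=O)(=O)OOS(=O)(=O)[O-]
Why: Elbs persulfate oxidation in which the phenolate attacks a peroxide oxygen through its para carbon (C5, the only free para position, since C1 is blocked), and acid hydrolysis of the aryl sulfate 10 then frees the hydroquinone while the hindered methyl ester survives.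

Step 8
Reactants: 11 methyl 2,5-dihydroxy-4-methoxy-6-methylbenzoate
Product: 12 methyl 2-hydroxy-4,5-dimethoxy-6-methylbenzoate
Conditions: MeI (1.1 equiv), K2CO3, acetone, reflux, under N2
Reagents that add atoms: iodomethane, CI
Why: Williamson ether synthesis that should pick the C5 hydroxyl, the only one not hydrogen-bonded to the ester, with inert gas keeping the hydroquinone from air oxidation.

Step 9
Reactants: 12 methyl 2-hydroxy-4,5-dimethoxy-6-methylbenzoate
Product: 13 methyl 2-(benzyloxy)-4,5-dimethoxy-6-methylbenzoate
Conditions: BnBr, K2CO3, DMF, 70 °C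
Reagents that add atoms: benzyl bromide, BrCc1ccccc1
Why: Williamson ether synthesis in a dipolar aprotic solvent with heating, which is the standard way to benzylate a chelated ortho-hydroxy benzoate.

Step 10
Reactants: 13 methyl 2-(benzyloxy)-4,5-dimethoxy-6-methylbenzoate
Product: 14 2-(benzyloxy)-4,5-dimethoxy-6-methylbenzoic acid (ring A acid)
Conditions: KOH, DMSO/H2O, 90 °C; then aq HCl, 0 °C
Reagents that add atoms: potassium hydroxide, [K+].[OH-]
Why: Saponification of the doubly ortho-substituted methyl ester needs poorly solvated hydroxide in hot aqueous DMSO, conditions that aryl methyl and benzyl ethers tolerate.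

Step 11
Reactants: 14 2-(benzyloxy)-4,5-dimethoxy-6-methylbenzoic acid; 15 methyl acetoacetate
Product: 17 methyl (E)-3-{[2-(benzyloxy)-4,5-dimethoxy-6-methylbenzoyl]oxy}but-2-enoate, via ring A acid chloride 16 (not isolated)
Conditions: (COCl)2, DMF (cat.), CH2Cl2, 0 °C to rt; evaporate; then 15, Et3N, CH2Cl2, 0 °C to rt
Reagents that add atoms: none
Why: Acid chloride formation by Vilsmeier-type activation is followed by O-acylation of the amine-generated enolate of the β-keto ester, the classical route to 3-acyloxybut-2-enoates, in which the hard, hindered aroyl chloride should favour oxygen over carbon.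

Step 12
Reactants: 17 methyl (E)-3-{[2-(benzyloxy)-4,5-dimethoxy-6-methylbenzoyl]oxy}but-2-enoate
Product: 18 (3Z)-4-methoxy-4-[(trimethylsilyl)oxy]buta-1,3-dien-2-yl 2-(benzyloxy)-4,5-dimethoxy-6-methylbenzoate (ring A-bearing ketene acetal diene; crude, used at once)
Conditions: Me3SiCl, then LiN(iPr)2 (commercial solution, 1.1 equiv), THF, −78 to 0 °C; evaporate, pentane, filter under Ar
Reagents that add atoms: chlorotrimethylsilane, C[Si](C)(C)Cl
Why: Kinetic γ-deprotonation and O-silylation, the standard preparation of 1-methoxy-1-silyloxybuta-1,3-dienes from 3-alkoxy- and 3-silyloxybut-2-enoates, should work here because lithium bound to the methyl ester carbonyl delivers the base to the cis γ-methyl group and the silyl chloride already present traps the dienolate on oxygen at −78 °C before the hindered, doubly ortho-substituted aroyl group can migrate or be expelled.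

**Union and end game**

Step 13
Reactants: 18 ring A-bearing ketene acetal diene (1.5 equiv); 7 benzyl 2-(benzyloxy)-4-(but-2-ynoyloxy)-6-methylbenzoate
Product: 20 benzyl 2-(benzyloxy)-4-{[4-{[2-(benzyloxy)-4,5-dimethoxy-6-methylbenzoyl]oxy}-2-hydroxy-6-methylbenzoyl]oxy}-6-methylbenzoate (protected tridepside, B C2 hydroxyl free), via cyclohexa-1,4-diene cycloadduct 19 (not isolated)
Conditions: PhMe, 120 °C, sealed tube; then 1 M HCl, THF, rt
Reagents that add atoms: none
Why: The ketene acetal end makes the CH2 terminus of 18 (future B C5) its most nucleophilic carbon, so it bonds to the β-carbon of ynoate 7 (future B C6, methyl-bearing) while the developing oxocarbenium carbon (future B C2) is captured by the α-carbon (future B C1), a concerted but strongly asynchronous normal-demand Diels–Alder reaction that gives the cyclohexa-1,4-diene 19. The closest known reaction type is the cycloaddition and aromatisation of 1-alkoxy-1-silyloxy- and 1,1-dialkoxy-3-silyloxybuta-1,3-dienes with 2-alkynoates to salicylates and resorcylates; here the diene C3 oxygen carries an aroyl group instead of silicon, a weaker donor that still polarises the diene in the same sense. Ring B closes in the intermolecular [4+2] mode, four carbons from the diene and two from the alkyne, forming B C1–B C2 and B C5–B C6. Adduct 19 has a mixed methyl silyl ketal at B C2 and a CH2 at B C5, so dilute acid collapses the ketal with loss of methanol and trimethylsilanol and tautomerisation gives the hydrogen-bonded B C2 phenol; the only sp3 centre formed (B C2 of 19) is racemic and is erased on aromatisation, so no stereocontrol is required. The selectivity needed is regiochemical (methyl-bearing alkyne carbon to B C5) and is secured by the matched polarisation of the donor-substituted diene and the conjugated aryl ester, while the absence of acidic O–H groups in both partners and the hindered, doubly ortho-substituted aroyl esters protect the diene from protonation and the esters from acyl transfer.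

Step 14
Reactants: 20 protected tridepside
Product: 21 4-{[4-[(2-hydroxy-4,5-dimethoxy-6-methylbenzoyl)oxy]-2-hydroxy-6-methylbenzoyl]oxy}-2-hydroxy-6-methylbenzoic acid (CNP0139469.0)
Conditions: H2 (1 atm), Pd/C (10 wt% palladium on carbon), EtOAc/THF, rt
Reagents that add atoms: none
Why: Catalytic hydrogenolysis of the two benzyl ethers and the benzyl ester is the standard closing step of depside syntheses, and the aryl ester links, methyl ethers and free phenols are inert to it.

**Compound list**

1 | orsellinic acid (2,4-dihydroxy-6-methylbenzoic acid) | Cc1cc(O)cc(O)c1C(=O)O | starting material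
2 | benzyl 2,4-dihydroxy-6-methylbenzoate | Cc1cc(O)cc(O)c1C(=O)OCc1ccccc1 | intermediate
3 | benzyl 4-(allyloxy)-2-hydroxy-6-methylbenzoate | C=CCOc1cc(C)c(C(=O)OCc2ccccc2)c(O)c1 | intermediate
4 | benzyl 4-(allyloxy)-2-(benzyloxy)-6-methylbenzoate | C=CCOc1cc(C)c(C(=O)OCc2ccccc2)c(OCc2ccccc2)c1 | intermediate
5 | benzyl 2-(benzyloxy)-4-hydroxy-6-methylbenzoate | Oc1cc(C)c(C(=O)OCc2ccccc2)c(OCc2ccccc2)c1 | intermediate
6 | but-2-ynoic acid | CC#CC(=O)O | starting material
7 | benzyl 2-(benzyloxy)-4-(but-2-ynoyloxy)-6-methylbenzoate | CC#CC(=O)Oc1cc(C)c(C(=O)OCc2ccccc2)c(OCc2ccccc2)c1 | intermediate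
8 | methyl orsellinate (methyl 2,4-dihydroxy-6-methylbenzoate) | Cc1cc(O)cc(O)c1C(=O)OC | starting material
9 | methyl 2-hydroxy-4-methoxy-6-methylbenzoate | COC(=O)c1c(C)cc(OC)cc1O | intermediate
10 | potassium 4-hydroxy-6-methoxy-3-(methoxycarbonyl)-2-methylphenyl sulfate | COC(=O)c1c(C)c(OS(=O)(=O)[O-])c(OC)cc1O.[K+] | intermediate
11 | methyl 2,5-dihydroxy-4-methoxy-6-methylbenzoate | COC(=O)c1c(C)c(O)c(OC)cc1O | intermediate
12 | methyl 2-hydroxy-4,5-dimethoxy-6-methylbenzoate | COC(=O)c1c(C)c(OC)c(OC)cc1O | intermediate
13 | methyl 2-(benzyloxy)-4,5-dimethoxy-6-methylbenzoate | COC(=O)c1c(C)c(OC)c(OC)cc1OCc1ccccc1 | intermediate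
14 | 2-(benzyloxy)-4,5-dimethoxy-6-methylbenzoic acid | OC(=O)c1c(C)c(OC)c(OC)cc1OCc1ccccc1 | intermediate
15 | methyl acetoacetate | CC(=O)CC(=O)OC | starting material
16 | 2-(benzyloxy)-4,5-dimethoxy-6-methylbenzoyl chloride | ClC(=O)c1c(C)c(OC)c(OC)cc1OCc1ccccc1 | intermediate
17 | methyl (E)-3-{[2-(benzyloxy)-4,5-dimethoxy-6-methylbenzoyl]oxy}but-2-enoate | COC(=O)/C=C(\C)OC(=O)c1c(C)c(OC)c(OC)cc1OCc1ccccc1 | intermediate
18 | (3Z)-4-methoxy-4-[(trimethylsilyl)oxy]buta-1,3-dien-2-yl 2-(benzyloxy)-4,5-dimethoxy-6-methylbenzoate | C=C(OC(=O)c1c(C)c(OC)c(OC)cc1OCc1ccccc1)/C=C(/OC)O[Si](C)(C)C | intermediate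
19 | benzyl 2-(benzyloxy)-4-{[4-{[2-(benzyloxy)-4,5-dimethoxy-6-methylbenzoyl]oxy}-6-methoxy-2-methyl-6-[(trimethylsilyl)oxy]cyclohexa-1,4-diene-1-carbonyl]oxy}-6-methylbenzoate (racemic) | COC1(O[Si](C)(C)C)C=C(OC(=O)c2c(C)c(OC)c(OC)cc2OCc2ccccc2)CC(C)=C1C(=O)Oc1cc(C)c(C(=O)OCc2ccccc2)c(OCc2ccccc2)c1 | intermediate
20 | benzyl 2-(benzyloxy)-4-{[4-{[2-(benzyloxy)-4,5-dimethoxy-6-methylbenzoyl]oxy}-2-hydroxy-6-methylbenzoyl]oxy}-6-methylbenzoate | COc1cc(OCc2ccccc2)c(C(=O)Oc2cc(C)c(C(=O)Oc3cc(C)c(C(=O)OCc4ccccc4)c(OCc4ccccc4)c3)c(O)c2)c(C)c1OC | intermediate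
21 | 4-{[4-[(2-hydroxy-4,5-dimethoxy-6-methylbenzoyl)oxy]-2-hydroxy-6-methylbenzoyl]oxy}-2-hydroxy-6-methylbenzoic acid (CNP0139469.0) | COc1cc(O)c(C(=O)Oc2cc(C)c(C(=O)Oc3cc(C)c(C(=O)O)c(O)c3)c(O)c2)c(C)c1OC | target

**Step count**

Total: 14 steps. Longest linear sequence: 9 steps (8 to 21 through steps 6–14); the ring C arm contributes 5 steps before the union.

**Steps most likely to fail**

1. Step 13. The cycloaddition may be slower than thermal decay or desilylation of the diene, because the acyloxy group is a weaker donor than a silyl ether and the alkyne carries a β-methyl group. Aromatisation could also proceed by loss of trimethylsilanol instead of methanol and leave a methyl ether on B C2. The fallback gives up the cycloaddition and builds the two ester links one after the other; it sets out from orsellinic acid 1 and comes back at 20. Carboxylate alkylation of 1 with allyl bromide and KHCO3 in DMF would give allyl 2,4-dihydroxy-6-methylbenzoate F1. Its non-chelated 4-hydroxyl would be acylated with acid chloride 16 (made from 14 as in step 11; Et3N, cat. DMAP, CH2Cl2) to give allyl 4-{[2-(benzyloxy)-4,5-dimethoxy-6-methylbenzoyl]oxy}-2-hydroxy-6-methylbenzoate F2. Deallylation with Pd(PPh3)4 and morpholine would free 4-{[2-(benzyloxy)-4,5-dimethoxy-6-methylbenzoyl]oxy}-2-hydroxy-6-methylbenzoic acid F3. Esterification of F3 with phenol 5 through the mixed anhydride (trifluoroacetic anhydride, toluene, rt) would give 20.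

2. Step 12. LiN(iPr)2 may deprotonate the ring A benzylic methyl group in competition with the γ-methyl group. The dienolate may also lose or transfer the aroyl group before it is silylated, and the silyl ketene acetal may hydrolyse during handling. The fallback keeps the ring B cycloaddition but uses the known bis-silyloxy diene and attaches ring A afterwards; it sets out from methyl acetoacetate 15 and ynoate 7 and comes back at 20. Silylation of 15 (Me3SiCl, Et3N) would give methyl (E)-3-[(trimethylsilyl)oxy]but-2-enoate F4, and LiN(iPr)2/Me3SiCl would convert it into (1Z)-1-methoxy-1,3-bis[(trimethylsilyl)oxy]buta-1,3-diene F5. Heating F5 with 7 in toluene would give the cycloadduct benzyl 2-(benzyloxy)-4-{[6-methoxy-2-methyl-4,6-bis[(trimethylsilyl)oxy]cyclohexa-1,4-diene-1-carbonyl]oxy}-6-methylbenzoate F6. Dilute acid would aromatise F6 to benzyl 2-(benzyloxy)-4-[(2,4-dihydroxy-6-methylbenzoyl)oxy]-6-methylbenzoate F7. Acylation of the non-chelated B C4 hydroxyl of F7 with acid chloride 16 (Et3N, cat. DMAP, CH2Cl2) would give 20.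

3. Step 7. Conversion in the persulfate oxidation may be low, and the electron-rich phenolate may be oxidised further to dark polymeric material. The fallback reaches the same hydroquinone by way of the quinone; it sets out from 9 and comes back at 11. Teuber oxidation of 9 with potassium nitrosodisulfonate ON(SO3K)2 in buffered aqueous acetone would give methyl 4-methoxy-2-methyl-3,6-dioxocyclohexa-1,4-diene-1-carboxylate F8, and reduction of F8 with Na2S2O4 in EtOAc/water would give 11.

**Further compounds**

F1 | step 13 | allyl 2,4-dihydroxy-6-methylbenzoate | C=CCOC(=O)c1c(C)cc(O)cc1O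
F2 | step 13 | allyl 4-{[2-(benzyloxy)-4,5-dimethoxy-6-methylbenzoyl]oxy}-2-hydroxy-6-methylbenzoate | C=CCOC(=O)c1c(C)cc(OC(=O)c2c(C)c(OC)c(OC)cc2OCc2ccccc2)cc1O
F3 | step 13 | 4-{[2-(benzyloxy)-4,5-dimethoxy-6-methylbenzoyl]oxy}-2-hydroxy-6-methylbenzoic acid | OC(=O)c1c(C)cc(OC(=O)c2c(C)c(OC)c(OC)cc2OCc2ccccc2)cc1O
F4 | step 12 | methyl (E)-3-[(trimethylsilyl)oxy]but-2-enoate | COC(=O)/C=C(\C)O[Si](C)(C)C
F5 | step 12 | (1Z)-1-methoxy-1,3-bis[(trimethylsilyl)oxy]buta-1,3-diene | C=C(O[Si](C)(C)C)/C=C(/OC)O[Si](C)(C)C
F6 | step 12 | benzyl 2-(benzyloxy)-4-{[6-methoxy-2-methyl-4,6-bis[(trimethylsilyl)oxy]cyclohexa-1,4-diene-1-carbonyl]oxy}-6-methylbenzoate (racemic) | COC1(O[Si](C)(C)C)C=C(O[Si](C)(C)C)CC(C)=C1C(=O)Oc1cc(C)c(C(=O)OCc2ccccc2)c(OCc2ccccc2)c1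
F7 | step 12 | benzyl 2-(benzyloxy)-4-[(2,4-dihydroxy-6-methylbenzoyl)oxy]-6-methylbenzoate | Cc1cc(O)cc(O)c1C(=O)Oc1cc(C)c(C(=O)OCc2ccccc2)c(OCc2ccccc2)c1
F8 | step 7 | methyl 4-methoxy-2-methyl-3,6-dioxocyclohexa-1,4-diene-1-carboxylate | COC(=O)C1=C(C)C(=O)C(OC)=CC1=O
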